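| setting | alpha | epsilon | oak | elm | birch | larch |
|---|---|---|---|---|---|---|
| substrate | 0.0098 M | 0.042 M | 0.020 M | 0.010 M | 0.032 M | 0.0080 M |
| reagent | 1.05 equiv | 1.05 equiv | 1.05 equiv | 1.05 equiv | 1.05 equiv | 1.05 equiv |
| free catalyst | 5 mol% | 5 mol% | 5 mol% | 5 mol% | 5 mol% | 5 mol% |
| remark | run made earlier | run made earlier |  |  |  |  |
| time |  |  | 8.0 h | 8.0 h | 8.0 h | 8.0 h |

| run | time / h | product / % |
|---|---|---|
| alpha | 0.667 | 0.7 |
| alpha | 1.33 | 2.9 |
| alpha | 3.00 | 6.5 |
| alpha | 8.00 | 21.5 |
| epsilon | 2.00 | 10.8 |
| epsilon | 4.00 | 23.1 |
| epsilon | 6.00 | 33.3 |
| epsilon | 8.00 | 44.8 |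

(each reading ± 1 percentage point)

* the flasks put in order of amount of product, in percent of the substrate charged, best first, at 8.0 h (oak / elm / birch / larch)
* the amount of product, in percent of the substrate charged of the flask you put first, at 8.0 h
* the amount of product, in percent of the substrate charged of the flask you put last, at 8.0 h



At early times the epsilon run makes 0.0540 /h of its charge per hour, and over its full length 0.0560 /h. So, within the scatter, its curve is straight, and I can describe a flask by the share of its charge that it turns to product each hour. Alpha ends at 21.5% and epsilon at 44.8%: concentration grows by a factor of 4.29, but percent yield only by 2.08, which gives an exponent of percent yield on concentration, not a reaction order, of 0.504.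

I assume that yield against concentration starts from zero and bends one way. For birch, the ceiling is epsilon's reading, since that richer flask gave more, and the floor is the straight line between alpha and epsilon, 37.6%. Scaling alpha by the exponent tightens this: I reckon birch at 0.0488 /h, its hourly gain, so 39.0% at 8.0 h. For larch, the ceiling is that line carried downward, 20.2%, and the floor is alpha's yield scaled straight with concentration, 17.6%. The exponent gives 19.4%. Oak comes to 30.8% and elm to 21.7%.

The forecast, birch > oak > elm > larch with 40% and 19%, stands inside both brackets, on the words “The order follows concentration.”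

The flasks give birch > oak > elm > larch, with birch at 38.9% and larch at 17.3%.

    reagent + free catalyst → catalyst intermediate A (k = 0.0590 /M/s)
    substrate + catalyst intermediate A ⇌ catalyst intermediate B (K = 260 /M, k = 0.0550 /M/s)
    catalyst intermediate B ⇌ catalyst intermediate C (K = 0.610, k = 5.70 × 10⁻⁴ /s)
    catalyst intermediate C → free catalyst + product (k = 0.130 /s)
    2 free catalyst ⇌ resting dimer (K = 360 /M, k = 0.400 /M/s)

Birch made 0.0486 /h over its run, against my hourly gain of 0.0488 /h, and larch lies 0.30 percentage points under its floor, with a reading scatter of 1 point. Carried to birch left until 5.0 h, the gain gives 24.4%, and that flask holds 25.0%. Larch stands at 17.3% mainly because it is read at 8.0 h: left until 80.0 h, larch reaches 90.9%.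

The numbers in the tables were computed for substances that don't exist; the scatter is artificial.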